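**Retrosynthetic overview**

1. The strategy rests on the 2,3-dihydrobenzofuran ring (O1–C2–C3–C3a–C7a), whose C2 carries H and the exocyclic C(CH3)2OH group. The unit aryl-O1–C2H–C(CH3)2–OH is the ring-contracted isomer of the aryl-O1–C(CH3)2–C3H(OH) unit of a 3-hydroxy-2,2-dimethylchroman, and that chromanol descends from a 2,2-dimethylchromene, a privileged substrate for catalytic asymmetric epoxidation.
2. Disconnection A: the C2–CH2 bond at the quaternary lactone carbon (C2 of the 2,5-dihydrofuran ring) is cut to the planar furanolate of a bis-O-benzyl butenolide ester and a (dihydrobenzofuran-5-yl)methyl bromide, joined under chiral phase-transfer catalysis.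
3. Disconnection B: the butenolide ring comes from aldol addition and lactonisation of 4-hydroxyphenylpyruvic acid with methyl glyoxylate.
4. Disconnection C: the bromide comes from (S)-2-(5-bromo-2,3-dihydrobenzofuran-2-yl)propan-2-ol, made by ring contraction of (R)-6-bromo-2,2-dimethylchroman-3-ol through participation of O1. The chromanol comes from 4-bromophenol and 3-chloro-3-methylbut-1-yne via the chromene and its (3R,4R)-epoxide.
5. Ring order: pyran ring of the chromene (Claisen/electrocyclisation), then the oxirane (formed and reductively opened), then contraction of the pyran to the dihydrofuran (key step). The butenolide ring is made separately by lactonisation, and the two halves are joined last.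

Key step: step 5

Assumption: the (R,R)-configured salen manganese chloride catalyst is taken to deliver the (3R,4R)-epoxide, as expected for 2,2-dimethylchromenes. The sense of induction of the ammonium catalyst in step 12 cannot be predicted, so the pseudoenantiomeric (cinchoninium) salt is used if the cinchonidinium salt favours the (2R) product.

**Route**

Step 1
Reactants: 1 4-bromophenol; 2 3-chloro-3-methylbut-1-yne
Product: 3 1-bromo-4-[(2-methylbut-3-yn-2-yl)oxy]benzene
Conditions: K2CO3, KI (cat.), CuI (cat.), acetone, reflux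
Reagents that add atoms: none
Why: O-alkylation of the phenoxide by the tertiary propargylic chloride (Williamson-type etherification), which the copper-assisted ionisation of the chloride to a propargyl/allenyl cation equivalent makes feasible at the hindered carbon.

Step 2
Reactants: 3 1-bromo-4-[(2-methylbut-3-yn-2-yl)oxy]benzene
Product: 4 6-bromo-2,2-dimethyl-2H-chromene
Conditions: N,N-diethylaniline, 190 °C
Reagents that add atoms: none
Why: Aromatic propargyl Claisen rearrangement, whose [3,3] shift, enolisation, 1,5-hydrogen shift and oxa-6π electrocyclisation run as one thermal cascade and should close the 2,2-dimethylpyran ring at either of the two equivalent ortho positions.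

Step 3
Reactants: 4 6-bromo-2,2-dimethyl-2H-chromene
Product: 5 (3R,4R)-6-bromo-3,4-epoxy-2,2-dimethylchroman
Conditions: (R,R)-Mn(salen)Cl [salen = N,N'-bis(3,5-di-tert-butylsalicylidene)-1,2-cyclohexanediamine dianion, trivalent manganese] (4 mol%), 4-phenylpyridine N-oxide, aq NaOCl (pH 11.3), CH2Cl2, 0 °C
Reagents that add atoms: sodium hypochlorite, [Na+].[O-]Cl
Why: Jacobsen–Katsuki epoxidation, in which the cis-disubstituted aryl-conjugated olefin approaches the oxo-manganese salen species side-on and the (R,R)-ligand exposes one enantioface, so that both epoxide stereocentres should be set as (3R,4R) by the catalyst.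

Step 4
Reactants: 5 (3R,4R)-6-bromo-3,4-epoxy-2,2-dimethylchroman
Product: 6 (R)-6-bromo-2,2-dimethylchroman-3-ol
Conditions: LiAlH4, THF, 0 °C
Reagents that add atoms: none
Why: Regioselective reductive epoxide opening by SN2 hydride attack at the benzylic C4, since C3 is neopentyl-like beside the gem-dimethyl carbon, so the C3–O bond and its (R) configuration are untouched and the aryl bromide should be inert at this temperature.

Step 5
Reactants: 6 (R)-6-bromo-2,2-dimethylchroman-3-ol
Product: 9 (S)-2-(5-bromo-2,3-dihydrobenzofuran-2-yl)propan-2-ol, via chromanyl triflate 7 (not isolated), via epoxonium triflate 8 (not isolated)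
Conditions: Tf2O, pyridine, CH2Cl2, −40 → −10 °C; then THF/H2O (1:1), NaHCO3, 0 °C → rt
Reagents that add atoms: water, O
Why: Pyridine-buffered triflation turns the C3 hydroxyl of 6 into the triflate 7, and in the half-chair that places this group pseudo-equatorial the O1–C2 bond is anti-periplanar to C3–OTf, so the aryl ether oxygen O1 displaces triflate from the rear in a 3-exo-tet closure to the O-aryl epoxonium ion 8, in which O1 bridges C2 and C3. Water then attacks 8 at the tertiary gem-dimethyl carbon C2, which carries most of the positive charge, breaking O1–C2 so that O1 stays bonded to the former C3 within the five-membered ring (O1, former C3, CH2, C3a, C7a) and C2 becomes the exocyclic tertiary carbinol. The closest known reaction type is neighbouring-group participation of the ring oxygen in solvolyses of 3-sulfonyloxy-2,2-dimethylchromans, the dihydropyran-to-hydroxyisopropyldihydrofuran contraction of pyranocoumarin and furanocoumarin chemistry. The only ring-forming event is the 3-exo-tet O1–C3 closure, which becomes the dihydrofuran ring once O1–C2 is cut, and the single stereocentre is not created anew but inverted stereospecifically, so (R)-C3 of 6 becomes (S)-C2 of 9 (the CIP ranking O > CMe2 > CH2 > H is the same before and after). The step needs opening of 8 at C2 to outrun return at C3 (which only regenerates 6 with net retention), E2 loss of a C4 proton to chromene 4, methyl migration and proton loss to the isopropenyl compound; the tertiary versus secondary character of the two epoxonium carbons, the neopentyl shielding of C3 against external nucleophiles, the still electron-rich aryl ether oxygen and the early addition of a large excess of water at low temperature should secure this.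

Step 6
Reactants: 9 (S)-2-(5-bromo-2,3-dihydrobenzofuran-2-yl)propan-2-ol
Product: 10 (S)-{[2-(5-bromo-2,3-dihydrobenzofuran-2-yl)propan-2-yl]oxy}triethylsilane
Conditions: TESOTf, 2,6-lutidine, CH2Cl2, 0 °C
Reagents that add atoms: triethylsilyl trifluoromethanesulfonate, CC[Si](CC)(CC)OS(=O)(=O)C(F)(F)F
Why: Silyl ether formation with a silyl triflate and a non-nucleophilic base is the standard way to cap a hindered tertiary alcohol and removes the only acidic proton before the organolithium step.

Step 7
Reactants: 10 (S)-{[2-(5-bromo-2,3-dihydrobenzofuran-2-yl)propan-2-yl]oxy}triethylsilane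
Product: 12 (S)-2-{2-[(triethylsilyl)oxy]propan-2-yl}-2,3-dihydrobenzofuran-5-carbaldehyde, via aryllithium 11 (not isolated)
Conditions: n-BuLi, THF, −78 °C; DMF, −78 → 0 °C; aq NH4Cl
Reagents that add atoms: N,N-dimethylformamide, CN(C)C=O
Why: Bromine–lithium exchange at −78 °C is faster than any attack on the silyl or aryl ether, and the aryllithium adds to DMF to give a hemiaminal alkoxide that releases the aldehyde on work-up (Bouveault-type formylation).

Step 8
Reactants: 12 (S)-2-{2-[(triethylsilyl)oxy]propan-2-yl}-2,3-dihydrobenzofuran-5-carbaldehyde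
Product: 13 (S)-(2-{2-[(triethylsilyl)oxy]propan-2-yl}-2,3-dihydrobenzofuran-5-yl)methanol
Conditions: NaBH4, MeOH, 0 °C
Reagents that add atoms: none
Why: Borohydride reduction of the aryl aldehyde to the benzylic alcohol, with no other reducible group present.

Step 9
Reactants: 13 (S)-(2-{2-[(triethylsilyl)oxy]propan-2-yl}-2,3-dihydrobenzofuran-5-yl)methanol
Product: 14 (S)-({2-[5-(bromomethyl)-2,3-dihydrobenzofuran-2-yl]propan-2-yl}oxy)triethylsilane
Conditions: CBr4, PPh3, CH2Cl2, 0 °C; used at once
Reagents that add atoms: carbon tetrabromide, BrC(Br)(Br)Br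
Why: The Appel reaction converts the primary benzylic alcohol into the bromide under neutral conditions that should leave the tertiary silyl ether and the dihydrobenzofuran intact.

Step 10
Reactants: 15 4-hydroxyphenylpyruvic acid; 16 methyl glyoxylate
Product: 18 methyl 4-hydroxy-3-(4-hydroxyphenyl)-5-oxo-2,5-dihydrofuran-2-carboxylate (racemic), via open-chain aldol adduct 17 (not isolated)
Conditions: DBU, DMF, 0 °C → rt; then 2 M HCl
Reagents that add atoms: none
Why: Aldol addition of the arylpyruvate enolate through its benzylic carbon to the highly electrophilic glyoxylate aldehyde, then acid-promoted 5-exo-trig lactonisation of the γ-hydroxy-α-keto acid and enolisation, is the established arylpyruvic acid plus aldehyde route to 4-hydroxy-3-aryl-5-oxo-2,5-dihydrofurans; the racemic C2 centre is planarised later.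

Step 11
Reactants: 18 methyl 4-hydroxy-3-(4-hydroxyphenyl)-5-oxo-2,5-dihydrofuran-2-carboxylate (racemic)
Product: 19 methyl 4-(benzyloxy)-3-[4-(benzyloxy)phenyl]-5-oxo-2,5-dihydrofuran-2-carboxylate (racemic)
Conditions: BnOH (2.1 equiv), PPh3, DIAD, THF, 0 °C → rt
Reagents that add atoms: benzyl alcohol, OCc1ccccc1
Why: Double Mitsunobu etherification, in which the acidic enol and phenol hydroxyls act as pronucleophiles toward the benzyloxyphosphonium ion, while the base-free conditions avoid the C2 carbanion that benzyl bromide and carbonate would C-benzylate.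

Step 12
Reactants: 19 methyl 4-(benzyloxy)-3-[4-(benzyloxy)phenyl]-5-oxo-2,5-dihydrofuran-2-carboxylate (racemic); 14 (S)-({2-[5-(bromomethyl)-2,3-dihydrobenzofuran-2-yl]propan-2-yl}oxy)triethylsilane
Product: 20 methyl (2S)-4-(benzyloxy)-3-[4-(benzyloxy)phenyl]-5-oxo-2-[((2S)-2-{2-[(triethylsilyl)oxy]propan-2-yl}-2,3-dihydrobenzofuran-5-yl)methyl]-2,5-dihydrofuran-2-carboxylate
Conditions: N-(9-anthracenylmethyl)-O-allylcinchonidinium bromide (10 mol%), Cs2CO3, toluene, −20 °C
Reagents that add atoms: none
Why: Proposed new method: carbonate removes the C2 proton (acidified by the ester and, vinylogously, by the lactone carbonyl) to give a planar 2-oxidofuran that travels into toluene as a tight ion pair with the chiral ammonium cation and is benzylated by 14 on the enantioface left open by the catalyst, attack at C2 rather than at the carbonyl-α carbon C4 being expected because C4 is flanked by its benzyloxy group and the aryl ring and C2 attack keeps the conjugated enol ether lactone; the remote (S) centre of 14 should not interfere with catalyst control, and the closest known reaction type is the cinchona-ammonium phase-transfer benzylation of cyclic β-keto esters, 3-substituted oxindoles and α-substituted malonates to quaternary stereocentres.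

Step 13
Reactants: 20 methyl (2S)-4-(benzyloxy)-3-[4-(benzyloxy)phenyl]-5-oxo-2-[((2S)-2-{2-[(triethylsilyl)oxy]propan-2-yl}-2,3-dihydrobenzofuran-5-yl)methyl]-2,5-dihydrofuran-2-carboxylate
Product: 21 methyl (2S)-4-(benzyloxy)-3-[4-(benzyloxy)phenyl]-2-{[(2S)-2-(2-hydroxypropan-2-yl)-2,3-dihydrobenzofuran-5-yl]methyl}-5-oxo-2,5-dihydrofuran-2-carboxylate
Conditions: HF·pyridine, pyridine, THF, 0 °C → rt
Reagents that add atoms: none
Why: Fluoride cleavage of the tertiary triethylsilyl ether with buffered HF·pyridine, under which the methyl ester, the lactone and both benzyl ethers should be stable.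

Step 14
Reactants: 21 methyl (2S)-4-(benzyloxy)-3-[4-(benzyloxy)phenyl]-2-{[(2S)-2-(2-hydroxypropan-2-yl)-2,3-dihydrobenzofuran-5-yl]methyl}-5-oxo-2,5-dihydrofuran-2-carboxylate
Product: 22 methyl (2S)-4-hydroxy-2-{[(2S)-2-(2-hydroxypropan-2-yl)-2,3-dihydrobenzofuran-5-yl]methyl}-3-(4-hydroxyphenyl)-5-oxo-2,5-dihydrofuran-2-carboxylate
Conditions: H2 (1 atm), Pd/C (10% palladium on carbon), EtOAc, rt
Reagents that add atoms: none
Why: Catalytic hydrogenolysis should cleave the benzyl enol ether and the benzyl aryl ether while the tetrasubstituted conjugated butenolide alkene, the aryl–oxygen bonds and both stereocentres stay untouched.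

**Compound list**

1 | 4-bromophenol | Oc1ccc(Br)cc1 | starting material
2 | 3-chloro-3-methylbut-1-yne | CC(C)(Cl)C#C | starting material
3 | 1-bromo-4-[(2-methylbut-3-yn-2-yl)oxy]benzene | C#CC(C)(C)Oc1ccc(Br)cc1 | intermediate
4 | 6-bromo-2,2-dimethyl-2H-chromene | Brc1ccc2c(c1)C=CC(C)(C)O2 | intermediate
5 | (3R,4R)-6-bromo-3,4-epoxy-2,2-dimethylchroman | Brc1ccc2c(c1)[C@@H]3[C@@H](O3)C(C)(C)O2 | intermediate
6 | (R)-6-bromo-2,2-dimethylchroman-3-ol | Brc1ccc2c(c1)C[C@@H](O)C(C)(C)O2 | intermediate
7 | (R)-6-bromo-2,2-dimethylchroman-3-yl trifluoromethanesulfonate | Brc1ccc2c(c1)C[C@@H](OS(=O)(=O)C(F)(F)F)C(C)(C)O2 | intermediate (not isolated)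
8 | O-aryl epoxonium ion bridging O1, C2 and C3 (C3 inverted), as its triflate | Brc1ccc2c(c1)C[C@H]3C(C)(C)[O+]23.[O-]S(=O)(=O)C(F)(F)F | intermediate (not isolated)
9 | (S)-2-(5-bromo-2,3-dihydrobenzofuran-2-yl)propan-2-ol | Brc1ccc2c(c1)C[C@@H](C(C)(C)O)O2 | intermediate
10 | (S)-{[2-(5-bromo-2,3-dihydrobenzofuran-2-yl)propan-2-yl]oxy}triethylsilane | Brc1ccc2c(c1)C[C@@H](C(C)(C)O[Si](CC)(CC)CC)O2 | intermediate
11 | (S)-(2-{2-[(triethylsilyl)oxy]propan-2-yl}-2,3-dihydrobenzofuran-5-yl)lithium | [Li]c1ccc2c(c1)C[C@@H](C(C)(C)O[Si](CC)(CC)CC)O2 | intermediate (not isolated)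
12 | (S)-2-{2-[(triethylsilyl)oxy]propan-2-yl}-2,3-dihydrobenzofuran-5-carbaldehyde | O=Cc1ccc2c(c1)C[C@@H](C(C)(C)O[Si](CC)(CC)CC)O2 | intermediate
13 | (S)-(2-{2-[(triethylsilyl)oxy]propan-2-yl}-2,3-dihydrobenzofuran-5-yl)methanol | OCc1ccc2c(c1)C[C@@H](C(C)(C)O[Si](CC)(CC)CC)O2 | intermediate
14 | (S)-({2-[5-(bromomethyl)-2,3-dihydrobenzofuran-2-yl]propan-2-yl}oxy)triethylsilane | BrCc1ccc2c(c1)C[C@@H](C(C)(C)O[Si](CC)(CC)CC)O2 | intermediate
15 | 4-hydroxyphenylpyruvic acid | O=C(O)C(=O)Cc1ccc(O)cc1 | starting material
16 | methyl glyoxylate | COC(=O)C=O | starting material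
17 | 4-hydroxy-3-(4-hydroxyphenyl)-5-methoxy-2,5-dioxopentanoic acid (open-chain aldol adduct, mixture of stereoisomers) | COC(=O)C(O)C(c1ccc(O)cc1)C(=O)C(=O)O | intermediate (not isolated)
18 | methyl 4-hydroxy-3-(4-hydroxyphenyl)-5-oxo-2,5-dihydrofuran-2-carboxylate (racemic) | COC(=O)C1OC(=O)C(O)=C1c1ccc(O)cc1 | intermediate
19 | methyl 4-(benzyloxy)-3-[4-(benzyloxy)phenyl]-5-oxo-2,5-dihydrofuran-2-carboxylate (racemic) | COC(=O)C1OC(=O)C(OCc2ccccc2)=C1c1ccc(OCc2ccccc2)cc1 | intermediate
20 | methyl (2S)-4-(benzyloxy)-3-[4-(benzyloxy)phenyl]-5-oxo-2-[((2S)-2-{2-[(triethylsilyl)oxy]propan-2-yl}-2,3-dihydrobenzofuran-5-yl)methyl]-2,5-dihydrofuran-2-carboxylate | COC(=O)[C@@]1(Cc2ccc3c(c2)C[C@@H](C(C)(C)O[Si](CC)(CC)CC)O3)OC(=O)C(OCc2ccccc2)=C1c1ccc(OCc2ccccc2)cc1 | intermediate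
21 | methyl (2S)-4-(benzyloxy)-3-[4-(benzyloxy)phenyl]-2-{[(2S)-2-(2-hydroxypropan-2-yl)-2,3-dihydrobenzofuran-5-yl]methyl}-5-oxo-2,5-dihydrofuran-2-carboxylate | COC(=O)[C@@]1(Cc2ccc3c(c2)C[C@@H](C(C)(C)O)O3)OC(=O)C(OCc2ccccc2)=C1c1ccc(OCc2ccccc2)cc1 | intermediate
22 | methyl (2S)-4-hydroxy-2-{[(2S)-2-(2-hydroxypropan-2-yl)-2,3-dihydrobenzofuran-5-yl]methyl}-3-(4-hydroxyphenyl)-5-oxo-2,5-dihydrofuran-2-carboxylate | COC(=O)[C@@]1(Cc2ccc3c(c2)C[C@@H](C(C)(C)O)O3)OC(=O)C(O)=C1c1ccc(O)cc1 | target

**Step count and risks**

Total step count: 14. Longest linear sequence: 12 steps (steps 1–9, then 12–14, from 4-bromophenol).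

Steps most likely to fail:

1. Step 12. The chiral ion pair may discriminate poorly between the two faces of the planar furanolate, or alkylation may stray to the carbonyl-α carbon C4 or to oxygen, which would erode configurational purity at C2. The fallback uses known chemistry, sets out from 19 and 14 and comes back at 20. Alkylation with an achiral base (K2CO3, Bu4NI, acetone, rt; plain C-alkylation of an ester-stabilised carbanion) should give 20 together with its (2R)-configured C2 epimer F1. Because the side-chain centre is already fixed as (S), the two are diastereomers and are separated by preparative HPLC (silica or a cellulose carbamate phase); 20 then enters step 13.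

2. Step 5. E2 loss of a C4 proton back to the chromene, proton loss from a methyl group of the epoxonium ion to an isopropenyl dihydrobenzofuran, or return of water at C3 may outrun opening at the tertiary carbon. The fallback sets out from 1 and comes back at 9. Ortho-C-prenylation of the sodium phenoxide (NaH, prenyl bromide, toluene) should give 4-bromo-2-(3-methylbut-2-en-1-yl)phenol F2. Acetylation (Ac2O, pyridine) gives 4-bromo-2-(3-methylbut-2-en-1-yl)phenyl acetate F3. Shi epoxidation (D-fructose-derived ketone, KHSO5, buffered MeCN/H2O, 0 °C) is expected to give (R)-4-bromo-2-[(3,3-dimethyloxiran-2-yl)methyl]phenyl acetate F4. K2CO3 in MeOH then removes the acetate, and the phenoxide opens the epoxide at its secondary carbon in a 5-exo-tet closure with inversion to give 9.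

3. Step 11. Etherification may stop at the mono-ether, or benzylation may occur at carbon of the ring instead of at the two oxygens. The fallback sets out from 16 and comes back at 19; it brings in the phenolic benzyl ether before the ring is made. Purchased 4-(benzyloxy)benzaldehyde F5 is condensed with hydantoin (ethanolamine, aq EtOH, reflux) to (Z)-5-[4-(benzyloxy)benzylidene]imidazolidine-2,4-dione F6. Hot aq NaOH, then HCl, hydrolyses it to 3-[4-(benzyloxy)phenyl]-2-oxopropanoic acid F7. F7 and 16 under the conditions of step 10 should give methyl 3-[4-(benzyloxy)phenyl]-4-hydroxy-5-oxo-2,5-dihydrofuran-2-carboxylate F8. Its single enol hydroxyl is benzylated (BnOH, PPh3, DIAD, one equivalent) to give 19.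

**Further compounds**

F1 | step 12 | methyl (2R)-4-(benzyloxy)-3-[4-(benzyloxy)phenyl]-5-oxo-2-[((2S)-2-{2-[(triethylsilyl)oxy]propan-2-yl}-2,3-dihydrobenzofuran-5-yl)methyl]-2,5-dihydrofuran-2-carboxylate | COC(=O)[C@]1(Cc2ccc3c(c2)C[C@@H](C(C)(C)O[Si](CC)(CC)CC)O3)OC(=O)C(OCc2ccccc2)=C1c1ccc(OCc2ccccc2)cc1
F2 | step 5 | 4-bromo-2-(3-methylbut-2-en-1-yl)phenol | CC(C)=CCc1cc(Br)ccc1O
F3 | step 5 | 4-bromo-2-(3-methylbut-2-en-1-yl)phenyl acetate | CC(C)=CCc1cc(Br)ccc1OC(C)=O
F4 | step 5 | (R)-4-bromo-2-[(3,3-dimethyloxiran-2-yl)methyl]phenyl acetate | CC1(C)O[C@@H]1Cc1cc(Br)ccc1OC(C)=O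
F5 | step 11 | 4-(benzyloxy)benzaldehyde (purchased) | O=Cc1ccc(OCc2ccccc2)cc1
F6 | step 11 | (Z)-5-[4-(benzyloxy)benzylidene]imidazolidine-2,4-dione | O=C1N/C(=C\c2ccc(OCc3ccccc3)cc2)C(=O)N1
F7 | step 11 | 3-[4-(benzyloxy)phenyl]-2-oxopropanoic acid | O=C(O)C(=O)Cc1ccc(OCc2ccccc2)cc1
F8 | step 11 | methyl 3-[4-(benzyloxy)phenyl]-4-hydroxy-5-oxo-2,5-dihydrofuran-2-carboxylate (racemic) | COC(=O)C1OC(=O)C(O)=C1c1ccc(OCc2ccccc2)cc1
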